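**Plan**

- Retrosynthesis: the two benzylic arm hydroxyls are first joined through a succinate (two ester C–O bonds, cleaved last). The tetrahydrofuran is then cut at O1–C2, O1–C5 and C3–C4, giving two tethered (E)-propenyl aryl ethers. Further cuts at the tether esters, the carbinol C–H bonds, the aryl–C(=O) bonds and the two C8–OAr bonds lead back to (E)-isoeugenol, the two lactate esters and 4-bromoveratrole.
- Enabling feature: C2–C3–C4–C5 with O1 is two arylpropene units linked through their β-carbons (C3–C4) and capped by one oxygen on the two benzylic carbons. Rings B and C are each already the 4-O-ether of one arm, so each half is an isoeugenol ether.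
- Forward: each arm is built on isoeugenol (Mitsunobu ether, Weinreb amide, aryl ketone, reduction) and the two halves are tied through succinate. One anodic oxidation in wet acetonitrile then forms C3–C4 and both C–O1 bonds and closes the only ring of the target (plus a temporary macrocycle). Methanolysis releases the target.
- Stereochemistry: C8 of each arm comes from a lactate with Mitsunobu inversion ((S)-lactate gives 8R, threo arm, ring C; (R)-lactate gives 8S, erythro arm, ring B). C7 comes from substrate-controlled ketone reduction (Felkin–Anh for threo, zinc chelation for erythro).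
- The four ring centres arise in the key step under the influence of alkene geometry and tether; the right diastereomer is then selected by chromatography.

Key step: step 12

Remark on the chemistry: numbering is O1, C2 (ring B), C3, C4, C5 (ring C) for the tetrahydrofuran and C7 (carbinol) / C8 (CH–OAr) for each arm; rings A and D are the veratryl rings. Read from the SMILES, the core is (2S,3S,4S,5R): ring B trans to the C3 methyl, methyls trans, ring C cis to the C4 methyl, aryl groups cis across O1. The arm on ring B is erythro (7R,8S) and the arm on ring C is threo (7R,8R). The core is therefore a kinetic, not the all-trans, arrangement.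

**Route**

Step 1
Reactants: 1 ethyl (S)-lactate; 2 (E)-isoeugenol
Product: 3 ethyl (R)-2-[2-methoxy-4-[(E)-prop-1-enyl]phenoxy]propanoate
Conditions: PPh3, DIAD, THF, 0 °C to rt
Reagents that add atoms: none
Why: Mitsunobu etherification, in which the phenol displaces the phosphonium-activated lactate hydroxyl by SN2, so C8 is set as (R) by inversion of the (S)-lactate centre under neutral conditions that leave the α-hydrogen and the (E)-propenyl group untouched.

Step 2
Reactants: 3 ethyl (R)-2-[2-methoxy-4-[(E)-prop-1-enyl]phenoxy]propanoate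
Product: 4 (R)-N-methoxy-2-[2-methoxy-4-[(E)-prop-1-enyl]phenoxy]-N-methylpropanamide
Conditions: MeNH(OMe)·HCl, iPrMgCl, THF, −20 °C
Reagents that add atoms: N,O-dimethylhydroxylamine hydrochloride, Cl.CNOC
Why: Weinreb amide formation by aminolysis of the ester with the chloromagnesium amide, fast enough at low temperature that the α-aryloxy stereocentre should not be enolised.

Step 3
Reactants: 5 4-bromoveratrole
Product: 6 (3,4-dimethoxyphenyl)magnesium bromide (titrated THF solution, used in steps 4 and 8)
Conditions: Mg turnings, I2 (cat.), THF, 40 °C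
Reagents that add atoms: magnesium, [Mg]
Why: Grignard reagent formation by insertion of magnesium into the C–Br bond of an electron-rich bromoarene, a routine preparation.

Step 4
Reactants: 4 (R)-Weinreb amide; 6 (3,4-dimethoxyphenyl)magnesium bromide
Product: 7 (R)-1-(3,4-dimethoxyphenyl)-2-[2-methoxy-4-[(E)-prop-1-enyl]phenoxy]propan-1-one
Conditions: THF, −10 to 0 °C; cold aq NH4Cl
Reagents that add atoms: none
Why: Weinreb ketone synthesis, in which the chelated tetrahedral adduct persists until the quench so the aryl group adds only once, and the cold buffered work-up should keep the (R) centre next to the new ketone.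

Step 5
Reactants: 7 (R)-aryloxy ketone
Product: 8 (1R,2R)-1-(3,4-dimethoxyphenyl)-2-[2-methoxy-4-[(E)-prop-1-enyl]phenoxy]propan-1-ol (threo)
Conditions: polymer-supported borohydride (Amberlite IRA-400, BH4− form), MeOH, 0 °C to rt
Reagents that add atoms: none
Why: Felkin–Anh-controlled ketone reduction, in which borohydride with a non-chelating ammonium counter-ion attacks anti to the electronegative aryloxy group, setting C7 as (R) and giving the threo alcohol.

Step 6
Reactants: 9 methyl (R)-lactate; 2 (E)-isoeugenol
Product: 10 methyl (S)-2-[2-methoxy-4-[(E)-prop-1-enyl]phenoxy]propanoate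
Conditions: PPh3, DIAD, THF, 0 °C to rt
Reagents that add atoms: none
Why: Mitsunobu etherification as in step 1, setting C8 of the erythro arm as (S) by SN2 inversion of the (R)-lactate centre.

Step 7
Reactants: 10 methyl (S)-2-aryloxypropanoate
Product: 11 (S)-N-methoxy-2-[2-methoxy-4-[(E)-prop-1-enyl]phenoxy]-N-methylpropanamide
Conditions: MeNH(OMe)·HCl, iPrMgCl, THF, −20 °C
Reagents that add atoms: N,O-dimethylhydroxylamine hydrochloride, Cl.CNOC
Why: Weinreb amide formation by magnesium-amide aminolysis of the ester, as in step 2, at a temperature where the stereocentre should hold.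

Step 8
Reactants: 11 (S)-Weinreb amide; 6 (3,4-dimethoxyphenyl)magnesium bromide
Product: 12 (S)-1-(3,4-dimethoxyphenyl)-2-[2-methoxy-4-[(E)-prop-1-enyl]phenoxy]propan-1-one
Conditions: THF, −10 to 0 °C; cold aq NH4Cl
Reagents that add atoms: none
Why: Weinreb ketone synthesis as in step 4, with single addition through the stable chelated adduct and retention of the (S) centre.

Step 9
Reactants: 12 (S)-aryloxy ketone
Product: 13 (1R,2S)-1-(3,4-dimethoxyphenyl)-2-[2-methoxy-4-[(E)-prop-1-enyl]phenoxy]propan-1-ol (erythro)
Conditions: Zn(BH4)2, Et2O, −20 to 0 °C; aq NH4Cl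
Reagents that add atoms: none
Why: Cram-chelate-controlled reduction, in which zinc bridges the carbonyl and aryloxy oxygens and hydride enters the five-membered chelate from the side of the C8 hydrogen, setting C7 as (R) and giving the erythro alcohol.

Step 10
Reactants: 13 erythro alcohol
Product: 14 4-{(1R,2S)-1-(3,4-dimethoxyphenyl)-2-[2-methoxy-4-[(E)-prop-1-enyl]phenoxy]propoxy}-4-oxobutanoic acid (hemisuccinate of 13)
Conditions: succinic anhydride, DMAP (cat.), pyridine, rt
Reagents that add atoms: succinic anhydride, O=C1CCC(=O)O1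
Why: DMAP-catalysed ring opening of a cyclic anhydride by a secondary alcohol, which stops cleanly at the mono-ester acid and acylates at oxygen, so no stereocentre is touched.

Step 11
Reactants: 14 hemisuccinate of 13; 8 threo alcohol
Product: 15 mixed succinate diester, (1R,2S)-arm of 13 and (1R,2R)-arm of 8 each esterified through its C7 oxygen
Conditions: EDC·HCl, DMAP, CH2Cl2, 0 °C to rt
Reagents that add atoms: none
Why: Steglich esterification of the free acid with the second benzylic alcohol, an O-acylation that keeps both carbinol configurations and ties the two different propenyl aryl ethers into one molecule.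

Step 12
Reactants: 15 mixed succinate diester
Product: 17 macrocyclic succinate-bridged tetrahydrofuran (core 2S,3S,4S,5R; ring B at C2 trans and ring C at C5 cis to the neighbouring methyl group), via macrocyclic bis-benzylic dication 16 (not isolated)
Conditions: undivided cell, reticulated vitreous carbon anode, Pt cathode; (4-BrC6H4)3N (20 mol %) as mediator, LiClO4 (0.1 M), NaHCO3 (solid), MeCN–H2O 19:1, 0 °C; slow addition of 15 (final concentration at most 1 mM), constant current to about 2 F/mol; then silica chromatography and preparative HPLC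
Reagents that add atoms: water, O
Why: Proposed new method: the anodically generated triarylaminium takes one electron from one 4-alkoxy-3-methoxy-(E)-propenylbenzene unit of 15 (the only groups it can oxidise, the acyloxy-substituted veratryl rings A and D being harder to oxidise), the radical cation adds with its β-carbon to the β-carbon of the tethered second alkene to form C3–C4, loss of a second electron gives the bis(4-alkoxybenzyl) dication 16, and one molecule of water is taken up so that its oxygen becomes O1, bonded to C2 and C5. The closest known reaction type is the oxidative 8–8' homodimerisation of 4-alkoxy-1-propenylbenzenes in the presence of water to 2,5-diaryl-3,4-dimethyltetrahydrofurans, together with aminium-mediated radical-cation couplings of such alkenes; running it between two different monomers inside one molecule is the untested part. Two rings close: the temporary 24-membered macrocycle by end-to-end radical-cation/alkene C–C coupling across the succinate, and the tetrahydrofuran by 5-exo-trig attack of the hydroxyl formed at one benzylic cation on the other, quinone-methide-like, cation. C3 and C4 are set in the C–C coupling, where the (E)-geometry of both alkenes and an anti approach of the two β-methyl groups should favour the trans-dimethyl linkage; C2 and C5 are set in the two C–O bond formations, where the short succinate is expected to reach across only when both aryl groups stand on the same face of the new ring, which disfavours the all-trans core and leaves the trans,trans,cis cores to which 17 belongs. The step needs hetero- over homo-coupling, which the tether and high dilution should secure, and a kinetic ring closure, which the bicarbonate buffer protects against acid equilibration towards the all-trans isomer. The sense of the core relative to the arms and the side of the cis junction are not controlled by the substrate, so 17 has to be separated from its diastereomers by chromatography.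

Step 13
Reactants: 17 macrocyclic succinate-bridged tetrahydrofuran
Product: 18 target, CNP0116650.9
Conditions: K2CO3 (cat.), MeOH–THF, rt
Reagents that add atoms: none
Why: Base-catalysed transesterification (Zemplén-type methanolysis) opens both benzylic esters and releases the two arm alcohols, while the tetrahydrofuran, the aryl ethers and all eight stereocentres are inert to carbonate in methanol.

**Compound list**

1 | ethyl (S)-lactate | C[C@H](O)C(=O)OCC | starting material
2 | (E)-isoeugenol | COc1cc(/C=C/C)ccc1O | starting material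
3 | ethyl (R)-2-[2-methoxy-4-[(E)-prop-1-enyl]phenoxy]propanoate | C/C=C/c1ccc(O[C@H](C)C(=O)OCC)c(OC)c1 | intermediate
4 | (R)-N-methoxy-2-[2-methoxy-4-[(E)-prop-1-enyl]phenoxy]-N-methylpropanamide | C/C=C/c1ccc(O[C@H](C)C(=O)N(C)OC)c(OC)c1 | intermediate
5 | 4-bromoveratrole | COc1ccc(Br)cc1OC | starting material
6 | (3,4-dimethoxyphenyl)magnesium bromide | COc1ccc([Mg]Br)cc1OC | intermediate
7 | (R)-1-(3,4-dimethoxyphenyl)-2-[2-methoxy-4-[(E)-prop-1-enyl]phenoxy]propan-1-one | C/C=C/c1ccc(O[C@H](C)C(=O)c2ccc(OC)c(OC)c2)c(OC)c1 | intermediate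
8 | (1R,2R)-1-(3,4-dimethoxyphenyl)-2-[2-methoxy-4-[(E)-prop-1-enyl]phenoxy]propan-1-ol (threo) | C/C=C/c1ccc(O[C@H](C)[C@H](O)c2ccc(OC)c(OC)c2)c(OC)c1 | intermediate
9 | methyl (R)-lactate | C[C@@H](O)C(=O)OC | starting material
10 | methyl (S)-2-[2-methoxy-4-[(E)-prop-1-enyl]phenoxy]propanoate | C/C=C/c1ccc(O[C@@H](C)C(=O)OC)c(OC)c1 | intermediate
11 | (S)-N-methoxy-2-[2-methoxy-4-[(E)-prop-1-enyl]phenoxy]-N-methylpropanamide | C/C=C/c1ccc(O[C@@H](C)C(=O)N(C)OC)c(OC)c1 | intermediate
12 | (S)-1-(3,4-dimethoxyphenyl)-2-[2-methoxy-4-[(E)-prop-1-enyl]phenoxy]propan-1-one | C/C=C/c1ccc(O[C@@H](C)C(=O)c2ccc(OC)c(OC)c2)c(OC)c1 | intermediate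
13 | (1R,2S)-1-(3,4-dimethoxyphenyl)-2-[2-methoxy-4-[(E)-prop-1-enyl]phenoxy]propan-1-ol (erythro) | C/C=C/c1ccc(O[C@@H](C)[C@H](O)c2ccc(OC)c(OC)c2)c(OC)c1 | intermediate
14 | 4-{(1R,2S)-1-(3,4-dimethoxyphenyl)-2-[2-methoxy-4-[(E)-prop-1-enyl]phenoxy]propoxy}-4-oxobutanoic acid | C/C=C/c1ccc(O[C@@H](C)[C@H](OC(=O)CCC(=O)O)c2ccc(OC)c(OC)c2)c(OC)c1 | intermediate
15 | mixed succinate diester of 13 (1R,2S arm) and 8 (1R,2R arm), both through O7 | C/C=C/c1ccc(O[C@@H](C)[C@H](OC(=O)CCC(=O)O[C@@H]([C@@H](C)Oc2ccc(/C=C/C)cc2OC)c3ccc(OC)c(OC)c3)c4ccc(OC)c(OC)c4)c(OC)c1 | intermediate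
16 | macrocyclic bis-benzylic dication (C3–C4 formed, trans-dimethyl, cationic C2 and C5) | COc1cc(ccc1O[C@@H](C)[C@H](OC(=O)CCC3=O)c2ccc(OC)c(OC)c2)[CH+][C@@H](C)[C@H](C)[CH+]c4ccc(O[C@H](C)[C@H](O3)c5ccc(OC)c(OC)c5)c(OC)c4 | intermediate
17 | macrocyclic succinate-bridged (2S,3S,4S,5R)-2,5-diaryl-3,4-dimethyltetrahydrofuran (ring B with 7R,8S arm at C2; ring C with 7R,8R arm at C5; the two O7 atoms joined as butanedioate) | COc1cc(ccc1O[C@@H](C)[C@H](OC(=O)CCC6=O)c2ccc(OC)c(OC)c2)[C@H]3O[C@@H](c4ccc(O[C@H](C)[C@H](O6)c5ccc(OC)c(OC)c5)c(OC)c4)[C@@H](C)[C@@H]3C | intermediate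
18 | CNP0116650.9 | COc1ccc([C@@H](O)[C@H](C)Oc2ccc([C@H]3O[C@@H](c4ccc(O[C@H](C)[C@H](O)c5ccc(OC)c(OC)c5)c(OC)c4)[C@@H](C)[C@@H]3C)cc2OC)cc1OC | target

**Count and risks**

Total: 13 steps. Longest linear sequence: 8 steps (9 → 10 → 11 → 12 → 13 → 14 → 15 → 17 → 18, steps 6 to 13).

Steps most likely to fail:

1. Step 12 (carries the new method). Several processes could defeat it:
   - Intermolecular coupling may outrun ring closure, giving oligomers and crossed dimers.
   - The radical cation may be hydrated or over-oxidised before it finds its partner.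
   - Cyclobutane formation or aryl trapping of the benzylic cation may compete with water capture.
   - The tetrahydrofuran may close with the wrong sense or the wrong cis junction, or equilibrate to the all-trans core.

   The fallback uses known chemistry only and builds the ring one bond at a time. It sets out from erythro alcohol 13, uses 1 and 6, and returns at target 18.
   - TBSCl and imidazole in DMF convert 13 into its silyl ether F1. Ozonolysis (O3, CH2Cl2–MeOH, −78 °C; Me2S) cuts the propenyl group to the aryl aldehyde F2.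
   - Brown (E)-crotylboration with the reagent from (−)-Ipc2BOMe sets C2 and C3 as the (1S,2S)-anti homoallylic alcohol F3.
   - Hydroboration–oxidation (9-BBN; NaBO3) gives the 1,4-diol F4, and TEMPO with PhI(OAc)2 oxidises it to the trans-4-methyl-5-aryl lactone F5.
   - Enolate methylation (LiN(SiMe3)2, MeI, −78 °C) anti to the existing methyl group sets C4 and gives the all-trans lactone F6.
   - iBu2AlH gives the lactol F7, and PhSO2H with CaCl2 gives the 2-benzenesulfonyl tetrahydrofuran F8.
   - The arylzinc bromide F9 (from 4-bromo-2-methoxyphenyl tert-butyldimethylsilyl ether, Mg then ZnBr2) displaces the sulfinate through the oxocarbenium ion. It should add cis to the neighbouring methyl group, setting C5 and giving the 2,5-diaryl tetrahydrofuran F10 with the core of the target.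
   - K2CO3 in MeOH removes only the aryl silyl ether and gives the phenol F11.
   - The threo arm is then built on F11 as in steps 1, 2, 4 and 5: Mitsunobu reaction with 1 gives the ester F12, magnesium-amide aminolysis the Weinreb amide F13, Grignard reagent 6 the ketone F14, and polymer-supported borohydride the threo alcohol F15.
   - Bu4NF removes the remaining silyl ether and gives 18.

2. Step 5. Facial selectivity may be poor if a chelated pathway competes with the Felkin–Anh pathway, giving the erythro epimer alongside 8.
   The fallback sets out from ketone 7 and returns at 15. Zn(BH4)2 reduces 7 under chelation control to the erythro alcohol F16, the epimer that chelation delivers reliably. Mitsunobu esterification of F16 with acid 14 (PPh3, DIAD, THF) then forms the benzylic ester with inversion at C7. The threo (1R,2R) configuration and the mixed succinate 15 thus arise together, replacing steps 5 and 11.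

3. Step 2 (step 7 is its mirror image). The α-aryloxy stereocentre may lose configuration through enolisation of the ester by the basic magnesium amide.
   The fallback sets out from ethyl (S)-lactate 1 and returns at amide 4; it makes the amide before the ether. Aminolysis of 1 (MeNH(OMe)·HCl, iPrMgCl, THF, −20 °C) gives the hydroxy Weinreb amide F17, whose magnesium alkoxide shields the α-hydrogen. Mitsunobu reaction of F17 with 2 then gives 4 with inversion under neutral conditions. The enantiomeric amide F18 from 9 enters at 11 in the same way.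

Further compounds
F1 | step 12 | tert-butyldimethylsilyl ether of 13 at O7 | C/C=C/c1ccc(O[C@@H](C)[C@H](O[Si](C)(C)C(C)(C)C)c2ccc(OC)c(OC)c2)c(OC)c1
F2 | step 12 | 4-{[(1R,2S)-1-(tert-butyldimethylsilyloxy)-1-(3,4-dimethoxyphenyl)propan-2-yl]oxy}-3-methoxybenzaldehyde | O=Cc1ccc(O[C@@H](C)[C@H](O[Si](C)(C)C(C)(C)C)c2ccc(OC)c(OC)c2)c(OC)c1
F3 | step 12 | (1S,2S)-1-aryl-2-methylbut-3-en-1-ol (aryl = ring B with silylated erythro arm) | C=C[C@H](C)[C@H](O)c1ccc(O[C@@H](C)[C@H](O[Si](C)(C)C(C)(C)C)c2ccc(OC)c(OC)c2)c(OC)c1
F4 | step 12 | (1S,2S)-1-aryl-2-methylbutane-1,4-diol | OCC[C@H](C)[C@H](O)c1ccc(O[C@@H](C)[C@H](O[Si](C)(C)C(C)(C)C)c2ccc(OC)c(OC)c2)c(OC)c1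
F5 | step 12 | (4S,5S)-5-aryl-4-methyloxolan-2-one | COc1cc(ccc1O[C@@H](C)[C@H](O[Si](C)(C)C(C)(C)C)c2ccc(OC)c(OC)c2)[C@H]3OC(=O)C[C@@H]3C
F6 | step 12 | (3S,4S,5S)-5-aryl-3,4-dimethyloxolan-2-one | COc1cc(ccc1O[C@@H](C)[C@H](O[Si](C)(C)C(C)(C)C)c2ccc(OC)c(OC)c2)[C@H]3OC(=O)[C@@H](C)[C@@H]3C
F7 | step 12 | (3S,4S,5S)-5-aryl-3,4-dimethyloxolan-2-ol (anomers) | COc1cc(ccc1O[C@@H](C)[C@H](O[Si](C)(C)C(C)(C)C)c2ccc(OC)c(OC)c2)[C@H]3OC(O)[C@@H](C)[C@@H]3C
F8 | step 12 | (3S,4S,5S)-5-aryl-2-(benzenesulfonyl)-3,4-dimethyloxolane | COc1cc(ccc1O[C@@H](C)[C@H](O[Si](C)(C)C(C)(C)C)c2ccc(OC)c(OC)c2)[C@H]3OC(S(=O)(=O)c4ccccc4)[C@@H](C)[C@@H]3C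
F9 | step 12 | [4-(tert-butyldimethylsilyloxy)-3-methoxyphenyl]zinc bromide | COc1cc([Zn]Br)ccc1O[Si](C)(C)C(C)(C)C
F10 | step 12 | (2S,3S,4S,5R)-tetrahydrofuran with ring B (silylated erythro arm) at C2 and 4-(tert-butyldimethylsilyloxy)-3-methoxyphenyl at C5 | COc1cc(ccc1O[C@@H](C)[C@H](O[Si](C)(C)C(C)(C)C)c2ccc(OC)c(OC)c2)[C@H]3O[C@@H](c4ccc(O[Si](C)(C)C(C)(C)C)c(OC)c4)[C@@H](C)[C@@H]3C
F11 | step 12 | ring C phenol of F10 | COc1cc(ccc1O[C@@H](C)[C@H](O[Si](C)(C)C(C)(C)C)c2ccc(OC)c(OC)c2)[C@H]3O[C@@H](c4ccc(O)c(OC)c4)[C@@H](C)[C@@H]3C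
F12 | step 12 | ethyl (R)-2-aryloxypropanoate on ring C of the core | COc1cc(ccc1O[C@@H](C)[C@H](O[Si](C)(C)C(C)(C)C)c2ccc(OC)c(OC)c2)[C@H]3O[C@@H](c4ccc(O[C@H](C)C(=O)OCC)c(OC)c4)[C@@H](C)[C@@H]3C
F13 | step 12 | (R)-Weinreb amide on ring C of the core | COc1cc(ccc1O[C@@H](C)[C@H](O[Si](C)(C)C(C)(C)C)c2ccc(OC)c(OC)c2)[C@H]3O[C@@H](c4ccc(O[C@H](C)C(=O)N(C)OC)c(OC)c4)[C@@H](C)[C@@H]3C
F14 | step 12 | (R)-veratryl ketone on ring C of the core | COc1cc(ccc1O[C@@H](C)[C@H](O[Si](C)(C)C(C)(C)C)c2ccc(OC)c(OC)c2)[C@H]3O[C@@H](c4ccc(O[C@H](C)C(=O)c5ccc(OC)c(OC)c5)c(OC)c4)[C@@H](C)[C@@H]3C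
F15 | step 12 | tert-butyldimethylsilyl ether of 18 at O7 of the erythro arm | COc1cc(ccc1O[C@@H](C)[C@H](O[Si](C)(C)C(C)(C)C)c2ccc(OC)c(OC)c2)[C@H]3O[C@@H](c4ccc(O[C@H](C)[C@H](O)c5ccc(OC)c(OC)c5)c(OC)c4)[C@@H](C)[C@@H]3C
F16 | step 5 | (1S,2R)-1-(3,4-dimethoxyphenyl)-2-[2-methoxy-4-[(E)-prop-1-enyl]phenoxy]propan-1-ol (erythro) | C/C=C/c1ccc(O[C@H](C)[C@@H](O)c2ccc(OC)c(OC)c2)c(OC)c1
F17 | step 2 | (S)-2-hydroxy-N-methoxy-N-methylpropanamide | C[C@H](O)C(=O)N(C)OC
F18 | step 2 | (R)-2-hydroxy-N-methoxy-N-methylpropanamide | C[C@@H](O)C(=O)N(C)OC
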